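The plan cuts the tetrahydrofuran ring (O, C1, C11a, C4a, C4; xenicane numbering) at O–C1 and at the ring-fusion bond C11a–C4a. The key step exploits the oxygenated C3 hydroxymethyl arm on C4. This arm carries the C1–C11a acyl unit as a temporary ester tether on a Sharpless epoxide spanning C4–C4a. One base treatment lets dienolate carbon C11a open the epoxide at C4a with inversion. The released C4 alkoxide then captures acyl carbon C1 and frees the C3 alcohol. Both bonds and two stereocentres form together. Lactone-to-ether reduction, ring-closing metathesis to the Z-cyclononene, dienyl coupling and palmitoylation complete the route from (S)-linalool.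

Key step: step 10

Atom names used below (xenicane numbering):
- C1 = ring OCH2
- C3 = CH2O(acyl)
- C4 = quaternary ring carbon
- C4a and C11a = ring-fusion carbons
- C5–C11 = remaining cyclononene carbons (C7 carbinol, C8=C9, C11 bearing the exocyclic methylene C19)
- C12–C15 = dienyl chain

Assumption: (S)-(+)-linalool (coriandrol) is taken as a commercial compound of high enantiomeric purity.

Step 1
Reactants: 1 (S)-(+)-linalool
Product: 2 (3S)-3,7-dimethyl-3-(triethylsilyloxy)octa-1,6-diene
Conditions: Et3SiOTf (1.3 equiv), 2,6-lutidine, CH2Cl2, 0 °C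
Reagents that add atoms: triethylsilyl triflate, CC[Si](CC)(CC)OS(=O)(=O)C(F)(F)F
Why: Silyl triflate silylation of a hindered tertiary alcohol leaves the C7 stereocentre untouched, and the ether prevents later 5-exo attack of the C7 oxygen on the C4–C4a epoxide.

Step 2
Reactants: 2 linalool triethylsilyl ether
Product: 3 (4S)-4-methyl-4-(triethylsilyloxy)hex-5-enal
Conditions: O3 (Sudan Red 7B end-point), CH2Cl2, −78 °C; then Me2S, −78 °C to rt
Reagents that add atoms: ozone, [O-][O+]=O
Why: Chemoselective ozonolysis works because the electron-rich trisubstituted alkene reacts much faster than the vinyl group shielded by quaternary C7, and the dye marks the end-point.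

Step 3
Reactants: 3 aldehyde
Product: 4 ethyl (2Z,6S)-2-bromo-6-methyl-6-(triethylsilyloxy)octa-2,7-dienoate
Conditions: Ph3P=CHCO2Et, NBS, CH2Cl2, −20 °C; then 3, −20 °C to rt
Reagents that add atoms: ethyl (triphenylphosphoranylidene)acetate, CCOC(=O)C=P(c1ccccc1)(c1ccccc1)c1ccccc1; N-bromosuccinimide, O=C1CCC(=O)N1Br
Why: Wittig olefination with a stabilised α-bromo ylide, made in situ by bromination of the parent ylide, places the ester trans to the chain and so should give the Z-bromoenoate.

Step 4
Reactants: 4 Z-bromoenoate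
Product: 5 ethyl (2E,6S)-6-methyl-6-(triethylsilyloxy)-2-[(trimethylsilyl)ethynyl]octa-2,7-dienoate
Conditions: HC≡CSiMe3, PdCl2(PPh3)2 (5 mol %), CuI (10 mol %), Et3N, THF, rt
Reagents that add atoms: ethynyltrimethylsilane, C#C[Si](C)(C)C
Why: Sonogashira coupling of an activated alkenyl bromide retains the alkene geometry, so the alkynyl group (C12–C13) ends cis to the C5 chain.

Step 5
Reactants: 5 enyne ester
Product: 6 (2E,6S)-6-methyl-6-(triethylsilyloxy)-2-[(trimethylsilyl)ethynyl]octa-2,7-dien-1-ol
Conditions: iBu2AlH (2.5 equiv), CH2Cl2, −78 °C; aq. KNaC4H4O6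
Reagents that add atoms: none
Why: 1,2-Reduction of the enoate with iBu2AlH at low temperature gives the allylic alcohol without touching the silylalkyne or the alkene geometry.

Step 6
Reactants: 6 enynol
Product: 7 {(2S,3S)-3-[(3S)-3-methyl-3-(triethylsilyloxy)pent-4-en-1-yl]-2-[(trimethylsilyl)ethynyl]oxiran-2-yl}methanol
Conditions: Ti(OiPr)4 (20 mol %), L-(+)-diethyl tartrate (24 mol %), tBuOOH, 4 Å molecular sieves, CH2Cl2, −20 °C
Reagents that add atoms: tert-butyl hydroperoxide, CC(C)(C)OO
Why: In the Sharpless asymmetric epoxidation, hydroxyl-directed oxygen transfer touches only the allylic C4=C4a alkene, and L-(+)-tartrate sets C4 and C4a as (2S,3S), as it does for other E-configured allylic alcohols.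

Step 7
Reactants: 8 3-chloro-2-(chloromethyl)prop-1-ene
Product: 9 2-(chloromethyl)penta-1,4-diene
Conditions: CH2=CHMgBr (0.5 equiv), CuI (5 mol %), THF, −30 °C to 0 °C
Reagents that add atoms: vinylmagnesium bromide, C=C[Mg]Br
Why: Copper-catalysed allylic substitution of a symmetrical bis-allylic dichloride gives the same product by direct and by allylic-shift attack, and excess 8 limits double substitution.

Step 8
Reactants: 9 2-(chloromethyl)penta-1,4-diene
Product: 11 3-methylidenehex-5-enoic acid, via allylmagnesium chloride 10 (not isolated)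
Conditions: Mg, THF, 0 °C; CO2, −78 °C to rt; aq. HCl
Reagents that add atoms: carbon dioxide, O=C=O
Why: Grignard formation and carboxylation are regiochemically safe because both termini of the 2-substituted allyl system are CH2.

Step 9
Reactants: 7 epoxy alcohol; 11 3-methylidenehex-5-enoic acid
Product: 12 {(2S,3S)-3-[(3S)-3-methyl-3-(triethylsilyloxy)pent-4-en-1-yl]-2-[(trimethylsilyl)ethynyl]oxiran-2-yl}methyl 3-methylidenehex-5-enoate
Conditions: DCC, DMAP (10 mol %), CH2Cl2, 0 °C
Reagents that add atoms: none
Why: Steglich esterification of the primary alcohol under cold, neutral conditions leaves the epoxide and the β,γ-unsaturation in place.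

Step 10
Reactants: 12 epoxy ester
Product: 14 (3R,4S,5S)-5-(hydroxymethyl)-4-[(3S)-3-methyl-3-(triethylsilyloxy)pent-4-en-1-yl]-3-(penta-1,4-dien-2-yl)-5-[(trimethylsilyl)ethynyl]oxolan-2-one, via hydroxy δ-lactone 13 (not isolated)
Conditions: LiN(SiMe3)2 (1.2 equiv), THF/DMPU, −78 °C to 0 °C; AcOH quench
Reagents that add atoms: none
Why: Proposed new method: LiN(SiMe3)2 forms the lithium dienolate of the β,γ-unsaturated ester, whose α-carbon C11a attacks the secondary epoxide carbon C4a anti to the C4a–O bond (6-endo-tet, chair-like) to give the alkoxide of δ-lactone 13, and this tertiary C4 alkoxide adds to the C1 carbonyl (5-exo-trig, through a 2,7-dioxabicyclo[2.2.1]heptane-type adduct) and expels the primary C3 alkoxide, which closes the γ-lactone ring O–C1–C11a–C4a–C4. The closest known reaction types are the Stork epoxynitrile (epoxy-enolate) cyclisation, the classical γ-butyrolactone synthesis from epoxides and ester or acid enolates, and base-induced translactonisation; only their combination through an acyloxy tether lacks precedent. C4a is set by stereospecific SN2 inversion of the Sharpless epoxide (the descriptor stays S because priorities change), C4 is carried through unchanged, and C11a is set trans to the C5 chain by the chair with both substituents equatorial, which is also the thermodynamic α-epimer. The step needs attack at C4a and not at C4, which is secured because C4 is fully substituted and carbanions open unsymmetrical epoxides at the less substituted carbon, while the approach angle C11a···C4a–C4 of about 120° fits a six-membered transition state. It also needs α- and not γ-reactivity of the dienolate, which is secured by ring size (six against eight atoms), and kinetic α-protonation on quench keeps the C11=C19 methylene out of conjugation. The acyl transfer is driven by the greater stability of γ- over δ-lactones and by exchange of a tertiary for a primary alkoxide.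

Step 11
Reactants: 14 hydroxy γ-lactone
Product: 15 lactol (C1 epimers) of 14
Conditions: iBu2AlH (3 equiv), CH2Cl2, −78 °C; aq. KNaC4H4O6
Reagents that add atoms: none
Why: Partial reduction of a γ-lactone with iBu2AlH stops at the aluminium lactolate at −78 °C, and one extra equivalent is consumed by the free alcohol.

Step 12
Reactants: 15 lactol
Product: 16 {(2S,3S,4R)-3-[(3S)-3-methyl-3-(triethylsilyloxy)pent-4-en-1-yl]-4-(penta-1,4-dien-2-yl)-2-[(trimethylsilyl)ethynyl]oxolan-2-yl}methanol
Conditions: Et3SiH (5 equiv), BF3·OEt2 (2 equiv), CH2Cl2, −78 °C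
Reagents that add atoms: none
Why: In this ionic reduction of a lactol, BF3 generates the five-membered oxocarbenium ion at C1 far faster than it ionises the tertiary silyl ether or the C4–O bond at −78 °C, Et3SiH delivers hydride, and no stereocentre is created.

Step 13
Reactants: 16 oxolane triene
Product: 17 bicyclic alcohol: trans-fused oxolane–(8Z)-cyclononene; (4S,4aS,7S,11aR); C4 bears CH2OH plus C≡C–SiMe3; C7 bears CH3 plus OSiEt3; C11 bears =CH2
Conditions: second-generation Hoveyda–Grubbs catalyst (10 mol %), 1,4-benzoquinone (20 mol %), toluene (1 mM), 80 °C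
Reagents that add atoms: none
Why: Ring-closing metathesis initiates at the unhindered allyl terminus (C9) and closes onto the C8 vinyl group; a nine-membered ring accommodates only the Z alkene, and the C11=C19 alkene and the silylated alkyne next to quaternary C4 are too hindered to compete.

Step 14
Reactants: 17 bicyclic alcohol
Product: 18 bicyclic diol: as 17 but C4 bears C≡CH and C7 bears OH; (4S,4aS,7S,11aR)
Conditions: Bu4NF (3 equiv), THF, 0 °C to rt
Reagents that add atoms: none
Why: Fluoride-mediated desilylation removes the alkynyl SiMe3 and the tertiary SiEt3 group in one operation, now that the epoxide and metathesis steps are past.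

Step 15
Reactants: 18 bicyclic diol
Product: 19 C3 palmitate of 18; (4S,4aS,7S,11aR)
Conditions: palmitoyl chloride (1.1 equiv), pyridine, DMAP (5 mol %), CH2Cl2, 0 °C
Reagents that add atoms: palmitoyl chloride, CCCCCCCCCCCCCCCC(=O)Cl
Why: DMAP-catalysed acylation discriminates the primary C3 alcohol from the unreactive tertiary allylic C7 alcohol.

Step 16
Reactants: 19 alkynyl palmitate
Product: 21 target CNP0150666.1; (4R,4aS,7S,8Z,11aR,12E), via alkenylboronate 20 (not isolated)
Conditions: B2pin2, CuCl (5 mol %), Xantphos (5 mol %), NaOtBu (10 mol %), MeOH (2 equiv), THF, rt; then Me2C=CHBr, Pd(dppf)Cl2 (5 mol %), aq. K3PO4, 45 °C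
Reagents that add atoms: bis(pinacolato)diboron, CC1(C)OB(OC1(C)C)B1OC(C)(C)C(C)(C)O1 (its boryl group stays only in 20); 1-bromo-2-methylprop-1-ene, CC(C)=CBr
Why: Copper-catalysed formal hydroboration (syn borylcupration, protonation by MeOH) puts boron on the terminal carbon away from quaternary C4 and tolerates the free alcohol, and Suzuki–Miyaura coupling with retention at both partners gives the E-dienyl chain.

Compound list
1 | (S)-(+)-linalool, (3S)-3,7-dimethylocta-1,6-dien-3-ol | C=C[C@@](C)(O)CCC=C(C)C | starting material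
2 | (3S)-3,7-dimethyl-3-(triethylsilyloxy)octa-1,6-diene | C=C[C@@](C)(O[Si](CC)(CC)CC)CCC=C(C)C | intermediate
3 | (4S)-4-methyl-4-(triethylsilyloxy)hex-5-enal | C=C[C@@](C)(O[Si](CC)(CC)CC)CCC=O | intermediate
4 | ethyl (2Z,6S)-2-bromo-6-methyl-6-(triethylsilyloxy)octa-2,7-dienoate | C=C[C@@](C)(O[Si](CC)(CC)CC)CC/C=C(\Br)C(=O)OCC | intermediate
5 | ethyl (2E,6S)-6-methyl-6-(triethylsilyloxy)-2-[(trimethylsilyl)ethynyl]octa-2,7-dienoate | C=C[C@@](C)(O[Si](CC)(CC)CC)CC/C=C(\C#C[Si](C)(C)C)C(=O)OCC | intermediate
6 | (2E,6S)-6-methyl-6-(triethylsilyloxy)-2-[(trimethylsilyl)ethynyl]octa-2,7-dien-1-ol | C=C[C@@](C)(O[Si](CC)(CC)CC)CC/C=C(\C#C[Si](C)(C)C)CO | intermediate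
7 | {(2S,3S)-3-[(3S)-3-methyl-3-(triethylsilyloxy)pent-4-en-1-yl]-2-[(trimethylsilyl)ethynyl]oxiran-2-yl}methanol | C=C[C@@](C)(O[Si](CC)(CC)CC)CC[C@@H]1O[C@@]1(C#C[Si](C)(C)C)CO | intermediate
8 | 3-chloro-2-(chloromethyl)prop-1-ene | C=C(CCl)CCl | starting material
9 | 2-(chloromethyl)penta-1,4-diene | C=CCC(=C)CCl | intermediate
10 | (2-methylidenepent-4-en-1-yl)magnesium chloride | C=CCC(=C)C[Mg]Cl | intermediate
11 | 3-methylidenehex-5-enoic acid | C=CCC(=C)CC(=O)O | intermediate
12 | epoxy ester of 7 with 11, (2S,3S)-oxirane | C=C[C@@](C)(O[Si](CC)(CC)CC)CC[C@@H]1O[C@@]1(C#C[Si](C)(C)C)COC(=O)CC(=C)CC=C | intermediate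
13 | (3R,4S,5S)-5-hydroxy-4-[(3S)-3-methyl-3-(triethylsilyloxy)pent-4-en-1-yl]-3-(penta-1,4-dien-2-yl)-5-[(trimethylsilyl)ethynyl]oxan-2-one | C=C[C@@](C)(O[Si](CC)(CC)CC)CC[C@H]1[C@H](C(=C)CC=C)C(=O)OC[C@@]1(O)C#C[Si](C)(C)C | intermediate
14 | (3R,4S,5S)-5-(hydroxymethyl)-4-[(3S)-3-methyl-3-(triethylsilyloxy)pent-4-en-1-yl]-3-(penta-1,4-dien-2-yl)-5-[(trimethylsilyl)ethynyl]oxolan-2-one | C=C[C@@](C)(O[Si](CC)(CC)CC)CC[C@H]1[C@H](C(=C)CC=C)C(=O)O[C@@]1(C#C[Si](C)(C)C)CO | intermediate
15 | lactol of 14 (C1 epimers) | C=C[C@@](C)(O[Si](CC)(CC)CC)CC[C@H]1[C@H](C(=C)CC=C)C(O)O[C@@]1(C#C[Si](C)(C)C)CO | intermediate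
16 | {(2S,3S,4R)-3-[(3S)-3-methyl-3-(triethylsilyloxy)pent-4-en-1-yl]-4-(penta-1,4-dien-2-yl)-2-[(trimethylsilyl)ethynyl]oxolan-2-yl}methanol | C=C[C@@](C)(O[Si](CC)(CC)CC)CC[C@H]1[C@H](C(=C)CC=C)CO[C@@]1(C#C[Si](C)(C)C)CO | intermediate
17 | trans-fused oxolane–(8Z)-cyclononene, (4S,4aS,7S,11aR), C4: CH2OH and C≡C–SiMe3, C7: CH3 and OSiEt3, C11: =CH2 | C=C1C/C=C\[C@@](C)(O[Si](CC)(CC)CC)CC[C@H]2[C@H]1CO[C@@]2(C#C[Si](C)(C)C)CO | intermediate
18 | bicyclic diol, (4S,4aS,7S,11aR), C4: CH2OH and C≡CH, C7: CH3 and OH | C=C1C/C=C\[C@@](C)(O)CC[C@H]2[C@H]1CO[C@@]2(C#C)CO | intermediate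
19 | C3 palmitate of 18, (4S,4aS,7S,11aR) | C=C1C/C=C\[C@@](C)(O)CC[C@H]2[C@H]1CO[C@@]2(C#C)COC(=O)CCCCCCCCCCCCCCC | intermediate
20 | (12E)-alkenyl pinacol boronate of 19, (4R,4aS,7S,11aR) | C=C1C/C=C\[C@@](C)(O)CC[C@H]2[C@H]1CO[C@@]2(/C=C/B3OC(C)(C)C(C)(C)O3)COC(=O)CCCCCCCCCCCCCCC | intermediate
21 | CNP0150666.1, (4R,4aS,7S,8Z,11aR,12E) | C=C1C/C=C\[C@@](C)(O)CC[C@H]2[C@H]1CO[C@@]2(/C=C/C=C(C)C)COC(=O)CCCCCCCCCCCCCCC | target

Total step count: 16. Longest linear sequence: 14 (steps 1–6 and 9–16).

Steps most likely to fail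

1. Step 10.
   - What may go wrong: the dienolate may fragment to a vinylketene and an epoxy alkoxide (followed by Payne migration). It may be reprotonated into conjugation. It may also fail to reach the rear of the C4a–O bond before it decomposes.
   - Fallback (known chemistry): it sets out from 7 and comes back at 14.
   - The primary alcohol of 7 is capped (NaH, 4-methoxybenzyl chloride, Bu4NI, THF, 0 °C) to give the p-methoxybenzyl ether F1.
   - F1 is opened bimolecularly at C4a by the dilithium dienediolate of acid 11 (LiN(iPr)2, 2.1 equiv, THF, 0 to 45 °C). This is the classical γ-lactone synthesis from an epoxide and a carboxylic acid dianion.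
   - Acidification in the same operation closes the protected γ-lactone F2.
   - DDQ in buffered CH2Cl2 removes the benzyl group and delivers 14.

2. Step 13.
   - What may go wrong: intermolecular metathesis (oligomerisation) may outrun closure of the strained trans-fused nine-membered ring, and ruthenium hydrides may shift the skipped diene.
   - Fallback: it sets out from 12 and comes back at 17.
   - Ring closure is moved to the strain-free stage. The second-generation Grubbs catalyst in dilute CH2Cl2 converts 12 into the thirteen-membered epoxy macrolactone F3, and the Z isomer is separated from the E isomer.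
   - LiN(SiMe3)2 then triggers the step 10 cascade across the ring. This contracts the macrocycle to the bicyclic hydroxy γ-lactone F4.
   - iBu2AlH gives the bicyclic lactol F5, and Et3SiH/BF3·OEt2 gives 17.

3. Step 6.
   - What may go wrong: oxygen transfer to the electron-poor, hindered enyne alkene may be slow, facial selectivity may erode, and titanium alkoxides may open the sensitive epoxy alcohol.
   - Fallback: it sets out from 6 and comes back at 7.
   - Hydroxyl-directed titanium delivery is abandoned for undirected chiral dioxirane oxidation (Shi epoxidation), a method suited to conjugated enynes.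
   - The catalyst is the L-sorbose-derived enantiomer of the Shi ketone, with KHSO5 and K2CO3 buffer in MeCN/dimethoxymethane at 0 °C. By the spiro transition-state model it should deliver the same (2S,3S) face.
   - No new compound is made.

Further compounds
F1 | step 10 | p-methoxybenzyl ether of 7, (2S,3S)-oxirane | C=C[C@@](C)(O[Si](CC)(CC)CC)CC[C@@H]1O[C@@]1(C#C[Si](C)(C)C)COCc1ccc(OC)cc1
F2 | step 10 | p-methoxybenzyl ether of 14, (3R,4S,5S) | C=C[C@@](C)(O[Si](CC)(CC)CC)CC[C@H]1[C@H](C(=C)CC=C)C(=O)O[C@@]1(C#C[Si](C)(C)C)COCc1ccc(OC)cc1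
F3 | step 13 | thirteen-membered (8Z)-epoxy macrolactone from 12 | C=C1C/C=C\[C@@](C)(O[Si](CC)(CC)CC)CC[C@@H]2O[C@@]2(C#C[Si](C)(C)C)COC(=O)C1
F4 | step 13 | bicyclic hydroxy γ-lactone, (4S,4aS,7S,11aR), C1 carbonyl analogue of 17 | C=C1C/C=C\[C@@](C)(O[Si](CC)(CC)CC)CC[C@H]2[C@H]1C(=O)O[C@@]2(C#C[Si](C)(C)C)CO
F5 | step 13 | bicyclic lactol of F4 (C1 epimers) | C=C1C/C=C\[C@@](C)(O[Si](CC)(CC)CC)CC[C@H]2[C@H]1C(O)O[C@@]2(C#C[Si](C)(C)C)CO
F0 | step 6 | none | none
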